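## Retrosynthetic overview

- Silyhermin B is a (2S)-5,7-dihydroxyflavanone whose C2 carries a trans-2-guaiacyl-3-(hydroxymethyl)-7-hydroxy-2,3-dihydrobenzofuran-5-yl group. The last C–C bond (flavanone C2 to benzofuran C5) is made by a rhodium-catalysed asymmetric 1,4-addition of benzofuran-5-boronate 15 to 5,7-bis(benzyloxy)chromone 19.
- The strategy rests on the dihydrofuran ring O1–C2(guaiacyl)–C3(CH2OH)–C3a–C7a. Its C3 carries the arene carbon C3a and a one-carbon branch, which is the pattern of a chroman-4-one whose carbonyl carbon C4 has been expelled from the ring. The unit is therefore built as a second flavanone, 10, and contracted by an oxidative 1,2-shift of ring A carbon C4a from C4 to C3.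
- Flavanone 10 comes from 8-(benzyloxy)-6-bromochromone 5 and the pivaloylated guaiacylboronic acid 9 by a first asymmetric 1,4-addition. The bromine is the later handle for the boronate.
- Ring order: pyranone of 5 (step 3), contracted to the dihydrofuran (step 8), then the pyranone of 19 (step 12), whose C2 becomes the last stereocentre in step 13. The three benzyl ethers are removed in step 14.

Key step: step 8

Assumption: the (R)-biaryl bisphosphine is taken to give the (2R)-flavanone and the (S)-ligand the (2S)-flavanone, as binap-type rhodium catalysts do with cyclic enones; if the sense is the reverse, the two ligand antipodes change places in steps 7 and 13.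

Abbreviation: MeO-F12-BIPHEP is 6,6'-dimethoxy-2,2'-bis[bis(3,4,5-trifluorophenyl)phosphino]-1,1'-biphenyl.

## Route

Step 1
Reactants: 1 2',3'-dihydroxyacetophenone
Product: 2 1-[3-(benzyloxy)-2-hydroxyphenyl]ethanone
Conditions: NaH (2.1 equiv), DMF, 0 °C; BnBr (1.0 equiv), 0 °C to rt; aq HCl work-up
Reagents that add atoms: benzyl bromide, BrCc1ccccc1
Why: In the dianion the C2' phenoxide is conjugated with and chelated to the acetyl group, so the Williamson alkylation by one equivalent of benzyl bromide should take place at the more nucleophilic C3' phenoxide.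

Step 2
Reactants: 2 1-[3-(benzyloxy)-2-hydroxyphenyl]ethanone
Product: 3 1-[3-(benzyloxy)-5-bromo-2-hydroxyphenyl]ethanone
Conditions: NBS (1.05 equiv), MeCN, 0 °C to rt
Reagents that add atoms: N-bromosuccinimide, O=C1CCC(=O)N1Br
Why: Electrophilic aromatic bromination is directed by the free phenol to its para position C5', which is also meta to the acetyl group and the only unhindered activated site, as in the bromination of o-vanillin.

Step 3
Reactants: 3 1-[3-(benzyloxy)-5-bromo-2-hydroxyphenyl]ethanone
Product: 5 8-(benzyloxy)-6-bromo-4H-chromen-4-one, via enaminone 4 (not isolated)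
Conditions: Me2NCH(OMe)2, toluene, 100 °C; evaporate; conc. HCl, CH2Cl2, rt
Reagents that add atoms: N,N-dimethylformamide dimethyl acetal, COC(OC)N(C)C
Why: Condensation of the methyl ketone with the formamide acetal gives the enaminone, and acid then drives 6-endo addition of the phenol to the β-carbon and loss of dimethylamine (the standard enaminone chromone synthesis).

Step 4
Reactants: 6 4-bromo-2-methoxyphenol
Product: 7 4-bromo-2-methoxyphenyl pivalate
Conditions: t-BuCOCl, Et3N, DMAP (cat.), CH2Cl2, 0 °C to rt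
Reagents that add atoms: pivaloyl chloride, CC(C)(C)C(=O)Cl
Why: DMAP-catalysed O-acylation of the phenol gives a hindered ester that survives the couplings and makes ring B electron-poor for the key step.

Step 5
Reactants: 7 4-bromo-2-methoxyphenyl pivalate
Product: 8 2-methoxy-4-(4,4,5,5-tetramethyl-1,3,2-dioxaborolan-2-yl)phenyl pivalate
Conditions: B2pin2, PdCl2(dppf) (cat.), KOAc, 1,4-dioxane, 90 °C
Reagents that add atoms: bis(pinacolato)diboron, CC1(C)OB(OC1(C)C)B1OC(C)(C)C(C)(C)O1
Why: Miyaura borylation, in which zerovalent palladium inserts into the aryl C–Br bond and acetate-assisted transmetalation with the diboron is followed by reductive elimination; the aryl pivalate is inert to palladium and to KOAc.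

Step 6
Reactants: 8 2-methoxy-4-(4,4,5,5-tetramethyl-1,3,2-dioxaborolan-2-yl)phenyl pivalate
Product: 9 [3-methoxy-4-(pivaloyloxy)phenyl]boronic acid
Conditions: NaIO4, NH4OAc, acetone/H2O, rt
Reagents that add atoms: water, O
Why: Periodate cleaves the pinacol released in the hydrolysis equilibrium to acetone, which drives the boronic ester to the free boronic acid under near-neutral conditions that spare the pivalate (oxidative deprotection of a pinacol boronate).

Step 7
Reactants: 5 8-(benzyloxy)-6-bromo-4H-chromen-4-one; 9 [3-methoxy-4-(pivaloyloxy)phenyl]boronic acid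
Product: 10 (2R)-8-(benzyloxy)-6-bromo-2-[3-methoxy-4-(pivaloyloxy)phenyl]chroman-4-one
Conditions: [RhCl(C2H4)2]2 (cat.), (R)-MeO-F12-BIPHEP, KOH aq (cat.), toluene/H2O, 40 °C
Reagents that add atoms: none
Why: Rhodium-catalysed asymmetric 1,4-addition of an arylboronic acid to a chromone (Hayashi–Miyaura reaction), in which the aryl–rhodium species adds to C2 on the face left open by the (R)-bisphosphine and so sets C2 as R, while the electron-poor ligand keeps the catalyst active for a chromone and the aryl bromide is inert to monovalent rhodium.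

Step 8
Reactants: 10 (2R)-8-(benzyloxy)-6-bromo-2-[3-methoxy-4-(pivaloyloxy)phenyl]chroman-4-one
Product: 13 methyl (2R,3R)-7-(benzyloxy)-5-bromo-2-[3-methoxy-4-(pivaloyloxy)phenyl]-2,3-dihydro-1-benzofuran-3-carboxylate, via enol ether 11 (not isolated), via iodane ketal 12 (not isolated)
Conditions: PhI(OAc)2 (1.3 equiv), H2SO4 (cat.), HC(OMe)3, rt; aq NaHCO3 work-up
Reagents that add atoms: trimethyl orthoformate, COC(OC)OC; water, O
Why: This is the known oxidative ring contraction of flavanones to methyl trans-2-aryl-2,3-dihydrobenzofuran-3-carboxylates by a trivalent iodine reagent in acidic trimethyl orthoformate, a relative of the thallium trinitrate rearrangement of aryl ketones: acid and orthoformate turn the ketone into enol ether 11, PhI(OAc)2 attacks its C3 on the face away from the C2 aryl group, and methanol caps C4 to give the 2,3-trans iodane ketal 12. In 12 the equatorial C3–I bond lies antiperiplanar to the ring bond C4–C4a, so C4a shifts from C4 to C3 through a bridged phenonium-like transition state as iodobenzene leaves, and C4, now outside the ring as a dimethoxycarbenium ion, is hydrolysed to the methyl ester on work-up. The dihydrofuran ring is thus closed by contraction of the pyranone through this suprafacial 1,2-shift (formally a 3-exo-tet attack of the arene ipso carbon on C3), not by an end-to-end cyclisation. The new stereocentre C3 is set by substrate control, since iodine enters anti to the C2 aryl group and is displaced with inversion, which places the ester trans to the aryl group (also the thermodynamic epimer); C2 takes no part and keeps its R configuration. The step needs migration of C4a in preference to the C2 aryl group (isoflavone), to loss of the C2 hydrogen (flavone) and to methanolysis at C3; C4a is ortho to the ring oxygen O1 and bridges readily, whereas ring B, with an acyloxy group para and a methoxy group meta to its point of attachment, is a poor migrating group and also disfavours acid ionisation of the C2–O1 bond.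

Step 9
Reactants: 13 methyl (2R,3R)-7-(benzyloxy)-5-bromo-2-[3-methoxy-4-(pivaloyloxy)phenyl]-2,3-dihydro-1-benzofuran-3-carboxylate
Product: 14 4-[(2R,3S)-7-(benzyloxy)-5-bromo-3-(hydroxymethyl)-2,3-dihydro-1-benzofuran-2-yl]-2-methoxyphenol
Conditions: LiAlH4, THF, 0 °C; aq potassium sodium tartrate work-up
Reagents that add atoms: none
Why: Lithium aluminium hydride reduces the methyl ester to the primary alcohol and cleaves the aryl pivalate to the phenol in one operation, faster at 0 °C than deprotonation at C3 or attack on the aryl bromide, so the trans arrangement is kept (C3 is named S only because the substituent priorities change).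

Step 10
Reactants: 14 4-[(2R,3S)-7-(benzyloxy)-5-bromo-3-(hydroxymethyl)-2,3-dihydro-1-benzofuran-2-yl]-2-methoxyphenol
Product: 15 4-[(2R,3S)-7-(benzyloxy)-3-(hydroxymethyl)-5-(4,4,5,5-tetramethyl-1,3,2-dioxaborolan-2-yl)-2,3-dihydro-1-benzofuran-2-yl]-2-methoxyphenol
Conditions: B2pin2, PdCl2(dppf) (cat.), KOAc, 1,4-dioxane, 85 °C
Reagents that add atoms: bis(pinacolato)diboron, CC1(C)OB(OC1(C)C)B1OC(C)(C)C(C)(C)O1
Why: Miyaura borylation of the aryl bromide, which has no ortho substituent; the weak base KOAc leaves the free phenol and primary alcohol largely un-ionised and does not touch the two stereocentres.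

Step 11
Reactants: 16 2',4',6'-trihydroxyacetophenone
Product: 17 1-[2,4-bis(benzyloxy)-6-hydroxyphenyl]ethanone
Conditions: BnBr (2.1 equiv), K2CO3, DMF, rt to 50 °C
Reagents that add atoms: benzyl bromide, BrCc1ccccc1
Why: Williamson benzylation stops after two ether groups because the last hydroxyl is hydrogen-bonded to the acetyl carbonyl and much less nucleophilic.

Step 12
Reactants: 17 1-[2,4-bis(benzyloxy)-6-hydroxyphenyl]ethanone
Product: 19 5,7-bis(benzyloxy)-4H-chromen-4-one, via enaminone 18 (not isolated)
Conditions: Me2NCH(OMe)2, toluene, 100 °C; evaporate; conc. HCl, CH2Cl2, rt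
Reagents that add atoms: N,N-dimethylformamide dimethyl acetal, COC(OC)N(C)C
Why: The same enaminone chromone synthesis as in step 3, with acid-promoted 6-endo closure of the chelated phenol and loss of dimethylamine.

Step 13
Reactants: 15 4-[(2R,3S)-7-(benzyloxy)-3-(hydroxymethyl)-5-(4,4,5,5-tetramethyl-1,3,2-dioxaborolan-2-yl)-2,3-dihydro-1-benzofuran-2-yl]-2-methoxyphenol; 19 5,7-bis(benzyloxy)-4H-chromen-4-one
Product: 20 (2S)-5,7-bis(benzyloxy)-2-[(2R,3S)-7-(benzyloxy)-3-(hydroxymethyl)-2-(4-hydroxy-3-methoxyphenyl)-2,3-dihydro-1-benzofuran-5-yl]chroman-4-one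
Conditions: [RhCl(C2H4)2]2 (cat.), (S)-MeO-F12-BIPHEP, KOH aq (0.3 equiv), 1,4-dioxane/H2O, 50 °C
Reagents that add atoms: none
Why: Rhodium-catalysed asymmetric 1,4-addition of an aryl pinacol boronate, hydrolysed in situ by the aqueous base, to the 5,7-dialkoxychromone, in which the (S)-ligand directs the aryl group to the face of C2 opposite to that used in step 7 and sets the flavanone centre as S under catalyst control, the remote centres of 15 having little influence and the free phenol and alcohol being tolerated in the aqueous medium.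

Step 14
Reactants: 20 (2S)-5,7-bis(benzyloxy)-2-[(2R,3S)-7-(benzyloxy)-3-(hydroxymethyl)-2-(4-hydroxy-3-methoxyphenyl)-2,3-dihydro-1-benzofuran-5-yl]chroman-4-one
Product: 21 silyhermin B
Conditions: H2 (1 atm), Pd/C (10 %), EtOAc/MeOH, rt
Reagents that add atoms: none
Why: Hydrogenolysis of the three aryl benzyl ethers over palladium on carbon at room temperature is much faster than cleavage of the two cyclic benzylic C–O bonds or reduction of the aryl ketone, so stopping at full debenzylation should give the target with all three stereocentres unchanged.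

## Compound list

1 | 2',3'-dihydroxyacetophenone | CC(=O)c1cccc(O)c1O | starting material
2 | 1-[3-(benzyloxy)-2-hydroxyphenyl]ethanone | CC(=O)c1cccc(OCc2ccccc2)c1O | intermediate
3 | 1-[3-(benzyloxy)-5-bromo-2-hydroxyphenyl]ethanone | CC(=O)c1cc(Br)cc(OCc2ccccc2)c1O | intermediate
4 | (E)-1-[3-(benzyloxy)-5-bromo-2-hydroxyphenyl]-3-(dimethylamino)prop-2-en-1-one (not isolated) | CN(C)/C=C/C(=O)c1cc(Br)cc(OCc2ccccc2)c1O | intermediate
5 | 8-(benzyloxy)-6-bromo-4H-chromen-4-one | O=c1ccoc2c(OCc3ccccc3)cc(Br)cc12 | intermediate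
6 | 4-bromo-2-methoxyphenol | COc1cc(Br)ccc1O | starting material
7 | 4-bromo-2-methoxyphenyl pivalate | COc1cc(Br)ccc1OC(=O)C(C)(C)C | intermediate
8 | 2-methoxy-4-(4,4,5,5-tetramethyl-1,3,2-dioxaborolan-2-yl)phenyl pivalate | COc1cc(B2OC(C)(C)C(C)(C)O2)ccc1OC(=O)C(C)(C)C | intermediate
9 | [3-methoxy-4-(pivaloyloxy)phenyl]boronic acid | COc1cc(B(O)O)ccc1OC(=O)C(C)(C)C | intermediate
10 | (2R)-8-(benzyloxy)-6-bromo-2-[3-methoxy-4-(pivaloyloxy)phenyl]chroman-4-one | COc1cc([C@H]2CC(=O)c3cc(Br)cc(OCc4ccccc4)c3O2)ccc1OC(=O)C(C)(C)C | intermediate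
11 | 4-[(2R)-8-(benzyloxy)-6-bromo-4-methoxy-2H-chromen-2-yl]-2-methoxyphenyl pivalate (enol ether, not isolated) | COc1cc([C@H]2C=C(OC)c3cc(Br)cc(OCc4ccccc4)c3O2)ccc1OC(=O)C(C)(C)C | intermediate
12 | 4-[(2S,3S)-3-[acetoxy(phenyl)-λ3-iodanyl]-8-(benzyloxy)-6-bromo-4,4-dimethoxychroman-2-yl]-2-methoxyphenyl pivalate (iodine trans to the aryl group; C2 arranged as in 10, descriptor changed by priorities only; not isolated) | COc1cc([C@H]2[C@H]([I](OC(C)=O)c5ccccc5)C(OC)(OC)c3cc(Br)cc(OCc4ccccc4)c3O2)ccc1OC(=O)C(C)(C)C | intermediate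
13 | methyl (2R,3R)-7-(benzyloxy)-5-bromo-2-[3-methoxy-4-(pivaloyloxy)phenyl]-2,3-dihydro-1-benzofuran-3-carboxylate (trans) | COc1cc([C@@H]2Oc3c(OCc4ccccc4)cc(Br)cc3[C@H]2C(=O)OC)ccc1OC(=O)C(C)(C)C | intermediate
14 | 4-[(2R,3S)-7-(benzyloxy)-5-bromo-3-(hydroxymethyl)-2,3-dihydro-1-benzofuran-2-yl]-2-methoxyphenol (trans) | COc1cc([C@@H]2Oc3c(OCc4ccccc4)cc(Br)cc3[C@H]2CO)ccc1O | intermediate
15 | 4-[(2R,3S)-7-(benzyloxy)-3-(hydroxymethyl)-5-(4,4,5,5-tetramethyl-1,3,2-dioxaborolan-2-yl)-2,3-dihydro-1-benzofuran-2-yl]-2-methoxyphenol | COc1cc([C@@H]2Oc3c(OCc4ccccc4)cc(B4OC(C)(C)C(C)(C)O4)cc3[C@H]2CO)ccc1O | intermediate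
16 | 2',4',6'-trihydroxyacetophenone | CC(=O)c1c(O)cc(O)cc1O | starting material
17 | 1-[2,4-bis(benzyloxy)-6-hydroxyphenyl]ethanone | CC(=O)c1c(O)cc(OCc2ccccc2)cc1OCc1ccccc1 | intermediate
18 | (E)-1-[2,4-bis(benzyloxy)-6-hydroxyphenyl]-3-(dimethylamino)prop-2-en-1-one (not isolated) | CN(C)/C=C/C(=O)c1c(O)cc(OCc2ccccc2)cc1OCc1ccccc1 | intermediate
19 | 5,7-bis(benzyloxy)-4H-chromen-4-one | O=c1ccoc2cc(OCc3ccccc3)cc(OCc3ccccc3)c12 | intermediate
20 | (2S)-5,7-bis(benzyloxy)-2-[(2R,3S)-7-(benzyloxy)-3-(hydroxymethyl)-2-(4-hydroxy-3-methoxyphenyl)-2,3-dihydro-1-benzofuran-5-yl]chroman-4-one | COc1cc([C@@H]2Oc3c(OCc4ccccc4)cc([C@@H]4CC(=O)c5c(OCc6ccccc6)cc(OCc6ccccc6)cc5O4)cc3[C@H]2CO)ccc1O | intermediate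
21 | silyhermin B, (2S)-5,7-dihydroxy-2-[(2R,3S)-7-hydroxy-3-(hydroxymethyl)-2-(4-hydroxy-3-methoxyphenyl)-2,3-dihydro-1-benzofuran-5-yl]chroman-4-one | COc1cc([C@@H]2Oc3c(O)cc([C@@H]4CC(=O)c5c(O)cc(O)cc5O4)cc3[C@H]2CO)ccc1O | target

## Step count and risks

Total step count: 14. Longest linear sequence: 9 steps (steps 1, 2, 3, 7, 8, 9, 10, 13, 14 from compound 1; equally steps 4, 5, 6, 7, 8, 9, 10, 13, 14 from compound 6).

The three steps most likely to fail:

**Step 8.** The iodane may be consumed by the wrong process: shift of the C2 aryl group, loss of the C2 hydrogen, or solvolysis at C3. Acid-promoted opening of the pyran ring could also erode the C2 configuration, and the meta bromine on the migrating ring may slow the shift.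
The fallback sets out from 10 and comes back at 13, and reaches the same C4a shift through a carbene-type rearrangement instead of an oxidation. The lithium enolate of 10 (LiN(SiMe3)2, THF, −78 °C) would be acylated with 2,2,2-trifluoroethyl trifluoroacetate to the 3-trifluoroacetyl ketone F1. Deacylative diazo transfer (MsN3, Et3N, MeCN/H2O) would give the 3-diazo ketone F2. Irradiation of F2 in methanol should bring about a Wolff rearrangement, in which C4a migrates from C4 to C3 and the ketene is trapped as the methyl ester. Protonation of the ester enol is expected to give the cis ester F3 along with 13, and DBU in toluene would equilibrate F3 to the trans ester 13.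

**Step 13.** Insertion of the electron-rich 5,7-dialkoxychromone into the aryl–rhodium bond may be slow, so that protodeboronation of the boronate wins, and facial control may be incomplete at this late stage.
The fallback sets out from 14 and comes back at 21, and builds the pyranone by aldol condensation and oxa-Michael closure. Benzylation of the phenol of 14 (BnBr, K2CO3, acetone) would give the benzyl ether F4. Bromine–lithium exchange on its lithium alkoxide (n-BuLi, 2.2 equiv, THF, −78 °C) and quenching with DMF would give the aldehyde F5. Claisen–Schmidt condensation of F5 with 17 (KOH, EtOH, rt) would give the 2'-hydroxychalcone F6. Cyclisation (NaOAc, EtOH, reflux) should give both C2 epimers, the (2S)-flavanone F7 and the (2R)-flavanone F8. These are diastereomers and would be separated by chromatography, with F8 returned to the equilibration through the chalcone. Hydrogenolysis of the four benzyl ethers of F7 under the conditions of step 14 would give 21.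

**Step 14.** Reduction may run on past debenzylation into the two cyclic benzylic C–O bonds (dihydrofuran C2–O1 and flavanone C2–O1), or stall with partly debenzylated material.
The fallback sets out from 20 and comes back at 21 with a non-reductive, Lewis-acid dealkylation: BCl3 with pentamethylbenzene as benzyl cation scavenger in CH2Cl2 at −78 °C, followed by a methanol quench. This fallback makes no compound outside the list (F0).

## Further compounds

F1 | step 8 | 4-[(2R)-8-(benzyloxy)-6-bromo-4-oxo-3-(trifluoroacetyl)chroman-2-yl]-2-methoxyphenyl pivalate (C3 not defined, enolisable) | COc1cc([C@H]2C(C(=O)C(F)(F)F)C(=O)c3cc(Br)cc(OCc4ccccc4)c3O2)ccc1OC(=O)C(C)(C)C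
F2 | step 8 | 4-[(2S)-8-(benzyloxy)-6-bromo-3-diazo-4-oxochroman-2-yl]-2-methoxyphenyl pivalate (C2 arranged as in 10) | COc1cc([C@H]2C(=[N+]=[N-])C(=O)c3cc(Br)cc(OCc4ccccc4)c3O2)ccc1OC(=O)C(C)(C)C
F3 | step 8 | methyl (2R,3S)-7-(benzyloxy)-5-bromo-2-[3-methoxy-4-(pivaloyloxy)phenyl]-2,3-dihydro-1-benzofuran-3-carboxylate (cis) | COc1cc([C@@H]2Oc3c(OCc4ccccc4)cc(Br)cc3[C@@H]2C(=O)OC)ccc1OC(=O)C(C)(C)C
F4 | step 13 | [(2R,3S)-7-(benzyloxy)-2-[4-(benzyloxy)-3-methoxyphenyl]-5-bromo-2,3-dihydro-1-benzofuran-3-yl]methanol | COc1cc([C@@H]2Oc3c(OCc4ccccc4)cc(Br)cc3[C@H]2CO)ccc1OCc1ccccc1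
F5 | step 13 | (2R,3S)-7-(benzyloxy)-2-[4-(benzyloxy)-3-methoxyphenyl]-3-(hydroxymethyl)-2,3-dihydro-1-benzofuran-5-carbaldehyde | COc1cc([C@@H]2Oc3c(OCc4ccccc4)cc(C=O)cc3[C@H]2CO)ccc1OCc1ccccc1
F6 | step 13 | (E)-1-[2,4-bis(benzyloxy)-6-hydroxyphenyl]-3-[(2R,3S)-7-(benzyloxy)-2-[4-(benzyloxy)-3-methoxyphenyl]-3-(hydroxymethyl)-2,3-dihydro-1-benzofuran-5-yl]prop-2-en-1-one | COc1cc([C@@H]2Oc3c(OCc4ccccc4)cc(/C=C/C(=O)c4c(O)cc(OCc5ccccc5)cc4OCc4ccccc4)cc3[C@H]2CO)ccc1OCc1ccccc1
F7 | step 13 | (2S)-5,7-bis(benzyloxy)-2-[(2R,3S)-7-(benzyloxy)-2-[4-(benzyloxy)-3-methoxyphenyl]-3-(hydroxymethyl)-2,3-dihydro-1-benzofuran-5-yl]chroman-4-one | COc1cc([C@@H]2Oc3c(OCc4ccccc4)cc([C@@H]4CC(=O)c5c(OCc6ccccc6)cc(OCc6ccccc6)cc5O4)cc3[C@H]2CO)ccc1OCc1ccccc1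
F8 | step 13 | (2R)-5,7-bis(benzyloxy)-2-[(2R,3S)-7-(benzyloxy)-2-[4-(benzyloxy)-3-methoxyphenyl]-3-(hydroxymethyl)-2,3-dihydro-1-benzofuran-5-yl]chroman-4-one | COc1cc([C@@H]2Oc3c(OCc4ccccc4)cc([C@H]4CC(=O)c5c(OCc6ccccc6)cc(OCc6ccccc6)cc5O4)cc3[C@H]2CO)ccc1OCc1ccccc1
F0 | step 14 | none | none
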